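**Plan**

1. Retrosynthesis: the last steps are desilylation, C1 ketone reduction and O8 acetylation. Ring B is cut at C8–C9 (homoaldol of a C9 homoenolate of a C1 ketone onto a C8 aldehyde). Earlier cuts are C6–C7 (syn aldol), C5–C6 and the C1–C9–C10 cyclopropane (vinyl addition, enol ether cyclopropanation) and C5=C10 (ring-closing metathesis), back to (R)-linalool.
2. Enabling feature: the oxygens on C1 (ring A) and C8 (ring B) are 1,4-related through C10–C9, so C9 is the β-carbon of a C1 ketone. A cyclopropanol C1–C9–C10 fused to ring A stores this homoenolate; its strain release forms C8–C9 and unveils the C1 carbonyl.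
3. Forward order: ring A from linalool, then the cyclopropane on ring A, then the acyclic C6–C7–C8 chain carrying the acrylate, then ring B, then three finishing steps.
4. Stereochemistry: C4 from (R)-linalool; C5 by cuprate addition anti to OSiEt3; C10 by cyclopropanation anti to the C5 substituent; C6 and C7 by the (S)-benzyloxazolidinone; C8 in the ring closure (chair, equatorial oxygen); C1 by axial hydride attack.

Key step: step 16

Remark: atoms carry eudesmane numbering (C1–C10 ring carbons, C11–C13 the acrylate, C14 and C15 the methyl groups on C10 and C4; α is the face opposite C14). (R)-(−)-Linalool of high enantiomeric purity, dimethyl itaconate and (S)-4-benzyl-1,3-oxazolidin-2-one are taken as purchased.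

**Route**

Step 1
Reactants: 1 (R)-(−)-linalool
Product: 2 (3R)-3,7-dimethyl-3-(triethylsilyloxy)octa-1,6-diene
Conditions: Et3SiOTf, 2,6-lutidine, CH2Cl2, −78 → 0 °C
Reagents that add atoms: triethylsilyl trifluoromethanesulfonate, CC[Si](CC)(CC)OS(=O)(=O)C(F)(F)F
Why: Silyl ether formation with a silyl triflate and a hindered pyridine base caps the tertiary allylic alcohol with a bulky, non-chelating group and leaves the chiral-pool stereocentre (C4) untouched.

Step 2
Reactants: 2 (3R)-3,7-dimethyl-3-(triethylsilyloxy)octa-1,6-diene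
Product: 4 (4R)-4-methyl-4-(triethylsilyloxy)hex-5-enal, via ozonide 3 (not isolated)
Conditions: O3 (1 equiv, dye end point), CH2Cl2, −78 °C; PPh3, −78 °C → rt
Reagents that add atoms: ozone, [O-][O+]=O
Why: Ozonolysis with reductive work-up should cleave the electron-rich trisubstituted alkene well before the monosubstituted vinyl group beside the quaternary carbon, giving the C1 aldehyde.

Step 3
Reactants: 4 (4R)-4-methyl-4-(triethylsilyloxy)hex-5-enal
Product: 5 (6R)-2,6-dimethyl-6-(triethylsilyloxy)octa-1,7-dien-3-ol (both C3 epimers)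
Conditions: isopropenylmagnesium bromide, THF, −78 → 0 °C; aq. NH4Cl
Reagents that add atoms: isopropenylmagnesium bromide, C=C(C)[Mg]Br
Why: Grignard 1,2-addition to the aldehyde brings in C10 with its methyl group; the new carbinol centre forms unselectively and is erased by the oxidation in step 5.

Step 4
Reactants: 5 (6R)-2,6-dimethyl-6-(triethylsilyloxy)octa-1,7-dien-3-ol
Product: 6 (4R)-2,4-dimethyl-4-(triethylsilyloxy)cyclohex-2-en-1-ol (both C1 epimers)
Conditions: second-generation Grubbs catalyst (3 mol%), CH2Cl2, 40 °C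
Reagents that add atoms: none
Why: Ring-closing metathesis between the vinyl group and the 1,1-disubstituted alkene closes ring A as a cyclohexene with the trisubstituted C5=C10 bond, driven by loss of ethylene.

Step 5
Reactants: 6 (4R)-2,4-dimethyl-4-(triethylsilyloxy)cyclohex-2-en-1-ol
Product: 7 (4R)-2,4-dimethyl-4-(triethylsilyloxy)cyclohex-2-en-1-one
Conditions: Dess–Martin periodinane, NaHCO3, CH2Cl2, 0 °C → rt
Reagents that add atoms: none
Why: Dess–Martin oxidation of the secondary allylic alcohol gives the enone and merges the two C1 epimers.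

Step 6
Reactants: 7 (4R)-2,4-dimethyl-4-(triethylsilyloxy)cyclohex-2-en-1-one
Product: 9 (3R,4R)-2,4-dimethyl-4-(triethylsilyloxy)-1-(trimethylsilyloxy)-3-vinylcyclohex-1-ene, via magnesium enolate 8 (not isolated)
Conditions: vinylmagnesium bromide, CuBr·SMe2 (10 mol%), Me3SiCl, HMPA, THF, −78 °C; Et3N, pentane work-up
Reagents that add atoms: vinylmagnesium bromide, C=C[Mg]Br; chlorotrimethylsilane, C[Si](C)(C)Cl
Why: Copper-catalysed conjugate addition accelerated by Me3SiCl/HMPA should deliver the vinyl group to C5 by axial attack anti to the pseudoaxial C4–OSiEt3 bond (trans to O4, cis to C15), and O-silylation of enolate 8 fixes the C1=C10 double bond regiospecifically.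

Step 7
Reactants: 9 (3R,4R)-2,4-dimethyl-4-(triethylsilyloxy)-1-(trimethylsilyloxy)-3-vinylcyclohex-1-ene
Product: 10 4,6-dimethyl-4-(triethylsilyloxy)-1-(trimethylsilyloxy)-5-vinylbicyclo[4.1.0]heptane (cyclopropane CH2 trans to the vinyl group, cis to OSiEt3)
Conditions: Et2Zn, CH2I2, CH2Cl2, 0 °C → rt; pyridine, then aq. NH4Cl
Reagents that add atoms: diiodomethane, ICI
Why: Simmons–Smith cyclopropanation (Furukawa variant) is fastest at the electron-rich silyl enol ether and should occur on the face opposite the pseudoaxial vinyl group on C5, placing the new CH2 (C9) trans to C6 and so setting the quaternary C10 and C1 of the cis-fused cyclopropane.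

Step 8
Reactants: 10 4,6-dimethyl-4-(triethylsilyloxy)-1-(trimethylsilyloxy)-5-vinylbicyclo[4.1.0]heptane
Product: 12 1,3-dimethyl-3-(triethylsilyloxy)-6-(trimethylsilyloxy)bicyclo[4.1.0]heptane-2-carbaldehyde, via ozonide 11 (not isolated)
Conditions: O3, CH2Cl2, −78 °C; PPh3, −78 °C → rt
Reagents that add atoms: ozone, [O-][O+]=O
Why: Ozonolysis of the only remaining alkene with reductive work-up gives the C6 aldehyde; the silyl ethers and the siloxycyclopropane are inert to ozone at −78 °C and no base is present to epimerise C5.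

Step 9
Reactants: 13 dimethyl itaconate
Product: 14 3-(methoxycarbonyl)but-3-enoic acid
Conditions: LiOH·H2O (1.0 equiv), THF–H2O, 0 °C; HCl to pH 2
Reagents that add atoms: lithium hydroxide, [Li+].[OH-]
Why: Ester hydrolysis with one equivalent of hydroxide should be selective for the non-conjugated, less hindered ester, leaving the conjugated methyl ester that becomes C12.

Step 10
Reactants: 14 3-(methoxycarbonyl)but-3-enoic acid; 15 (S)-4-benzyl-1,3-oxazolidin-2-one
Product: 18 (4S)-4-benzyl-3-[3-(methoxycarbonyl)but-3-enoyl]-1,3-oxazolidin-2-one, via mixed pivalic anhydride 16 (not isolated), via lithium oxazolidinide 17 (not isolated)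
Conditions: 14, t-BuCOCl, Et3N, THF, −78 → 0 °C; separately 15, n-BuLi, THF, −78 °C; combine at −78 °C; aq. NH4Cl
Reagents that add atoms: none
Why: N-Acylation of the lithiated oxazolidinone by the mixed pivalic anhydride at low temperature (standard Evans imide synthesis) avoids amine-induced migration of the double bond into conjugation.

Step 11
Reactants: 18 (4S)-4-benzyl-3-[3-(methoxycarbonyl)but-3-enoyl]-1,3-oxazolidin-2-one; 12 aldehyde
Product: 21 Evans syn-aldol adduct (C8 imide; free 6-hydroxyl; C6/C7 as in the target), via dibutylboron Z-enolate 19 (not isolated), via dibutylboron aldolate 20 (not isolated)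
Conditions: 18 (1.5 equiv), Bu2BOTf, i-Pr2NEt, CH2Cl2, −78 → 0 °C; 12, −78 → 0 °C; pH 7 buffer, MeOH, H2O2, 0 °C
Reagents that add atoms: none
Why: Evans syn-aldol reaction in which Z-enolate 19 reacts at its α-carbon through a Zimmerman–Traxler chair; the (S)-benzyl auxiliary blocks one enolate face and so should fix C7 and the syn-related C6 in the sense of the target by reagent control, which matters because the aldehyde has two similar quaternary neighbours.

Step 12
Reactants: 21 Evans syn-aldol adduct
Product: 22 6-O-triethylsilyl ether of 21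
Conditions: Et3SiOTf, 2,6-lutidine, CH2Cl2, −78 → −20 °C
Reagents that add atoms: triethylsilyl trifluoromethanesulfonate, CC[Si](CC)(CC)OS(=O)(=O)C(F)(F)F
Why: Silylation of the hindered secondary alcohol with the silyl triflate protects O6, so that no alkoxide at C6 can later cause retro-aldol cleavage or lactonisation onto C12.

Step 13
Reactants: 22 6-O-triethylsilyl ether
Product: 23 cyclopropanol (Me3Si removed from O1)
Conditions: PPTS (cat.), MeOH–CH2Cl2, 0 °C
Reagents that add atoms: none
Why: Acid-catalysed methanolysis (selective desilylation) cleaves the trimethylsilyl ether far faster than the hindered secondary and tertiary triethylsilyl ethers and does not touch the imide.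

Step 14
Reactants: 23 cyclopropanol imide
Product: 24 C8 primary alcohol
Conditions: LiBH4, MeOH (1 equiv), THF, 0 °C; aq. NH4Cl, 0 °C
Reagents that add atoms: none
Why: Reductive removal of the auxiliary with LiBH4, which attacks the activated imide carbonyl in preference to the conjugated methyl ester; a cold quench limits lactonisation of the new alcohol onto C12.

Step 15
Reactants: 24 C8 primary alcohol
Product: 25 C8 aldehyde with free cyclopropanol
Conditions: Dess–Martin periodinane, NaHCO3, CH2Cl2, 0 °C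
Reagents that add atoms: none
Why: Dess–Martin oxidation under buffered, base-free conditions should give the aldehyde without epimerising the doubly activated C7–H; the tertiary cyclopropanol has no carbinol hydrogen to oxidise.

Step 16
Reactants: 25 C8 aldehyde with free cyclopropanol
Product: 29 methyl 8α-hydroxy-1-oxo-4α,6α-bis(triethylsilyloxy)eudesm-11(13)-en-12-oate, via ethylzinc cyclopropoxide 26 (not isolated), via zinc homoenolate 27 (not isolated), via zinc alkoxide 28 (not isolated)
Conditions: Et2Zn (1.1 equiv), 2,2′-bipyridine, THF–DMSO, 0 → 25 °C; aq. NH4Cl, 0 °C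
Reagents that add atoms: none
Why: Proposed new method: Et2Zn deprotonates the tertiary cyclopropanol to cyclopropoxide 26, and relief of the strain of the bicyclo[4.1.0]heptane opens the less substituted C1–C9 bond to the chelated β-zincio ketone 27, whose primary C9–Zn bond adds to the C8 aldehyde to give alkoxide 28. The closest known reaction types are the Et2Zn-mediated opening of cyclopropanols to zinc homoenolates that are trapped by enones or allyl electrophiles, and the addition of zinc and titanium ester homoenolates to aldehydes; the 1,2-addition of a cyclopropanol-derived ketone homoenolate to an aldehyde, used to close a ring, is the new element. Ring B closes in the 6-exo-trig mode (C9 attacks the C8 carbonyl carbon, the oxygen stays outside the ring). C8 is set by a chair transition state of the forming ring with C6–OSiEt3 and the C7 acrylate equatorial and the aldehyde oxygen pseudo-equatorial, because the axial alternative meets the axial C14 methyl; this should give the 8α alcohol, and C10 keeps its configuration because only C1–C9 breaks. The step needs 1,2-addition to the aldehyde instead of conjugate addition to the acrylate (a seven-membered closure) and needs C–C bond formation to outrun proton transfer; the six-membered geometry, the fully substituted C10 (no α-hydrogen, so no enolised homoenolate) and the low basicity of alkylzinc species should secure this.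

Step 17
Reactants: 29 methyl 8α-hydroxy-1-oxo-4α,6α-bis(triethylsilyloxy)eudesm-11(13)-en-12-oate
Product: 30 methyl 8α-acetoxy-1-oxo-4α,6α-bis(triethylsilyloxy)eudesm-11(13)-en-12-oate
Conditions: Ac2O, pyridine, DMAP (cat.), CH2Cl2, 0 °C → rt
Reagents that add atoms: acetic anhydride, CC(=O)OC(C)=O
Why: DMAP-catalysed acetylation of the only free hydroxyl installs the C8 acetate.

Step 18
Reactants: 30 methyl 8α-acetoxy-1-oxo-4α,6α-bis(triethylsilyloxy)eudesm-11(13)-en-12-oate
Product: 31 methyl 8α-acetoxy-1β-hydroxy-4α,6α-bis(triethylsilyloxy)eudesm-11(13)-en-12-oate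
Conditions: NaBH4, CeCl3·7H2O, MeOH, −78 → −20 °C; aq. NH4Cl
Reagents that add atoms: none
Why: Luche reduction, in which hydride should attack the C1 ketone along the axial trajectory on the α face, away from the axial C14 methyl, to give the equatorial 1β-alcohol, while CeCl3 suppresses conjugate reduction of the acrylate.

Step 19
Reactants: 31 methyl 8α-acetoxy-1β-hydroxy-4α,6α-bis(triethylsilyloxy)eudesm-11(13)-en-12-oate
Product: 32 methyl 8α-acetoxy-1β,4α,6α-trihydroxyeudesm-11(13)-en-12-oate (CNP0272656.1)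
Conditions: HF·pyridine, pyridine, THF, 0 °C → rt
Reagents that add atoms: none
Why: Pyridine-buffered fluoride desilylation should remove both triethylsilyl ethers while the acetate and the acrylate ester survive and the freed 6-hydroxyl is not pushed to lactonise.

**Compound list**

1 | (R)-(−)-linalool, (3R)-3,7-dimethylocta-1,6-dien-3-ol | CC(C)=CCC[C@@](C=C)(C)O | starting material
2 | (3R)-3,7-dimethyl-3-(triethylsilyloxy)octa-1,6-diene | CC(C)=CCC[C@@](C=C)(C)O[Si](CC)(CC)CC | intermediate
3 | ozonide (1,2,4-trioxolane) of the 6,7-alkene of 2 | CC1(C)OOC(CC[C@@](C=C)(C)O[Si](CC)(CC)CC)O1 | intermediate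
4 | (4R)-4-methyl-4-(triethylsilyloxy)hex-5-enal | O=CCC[C@@](C=C)(C)O[Si](CC)(CC)CC | intermediate
5 | (6R)-2,6-dimethyl-6-(triethylsilyloxy)octa-1,7-dien-3-ol, both C3 epimers | C=C(C)C(O)CC[C@@](C=C)(C)O[Si](CC)(CC)CC | intermediate
6 | (4R)-2,4-dimethyl-4-(triethylsilyloxy)cyclohex-2-en-1-ol, both C1 epimers | OC1CC[C@@](C=C1C)(C)O[Si](CC)(CC)CC | intermediate
7 | (4R)-2,4-dimethyl-4-(triethylsilyloxy)cyclohex-2-en-1-one | O=C1CC[C@@](C=C1C)(C)O[Si](CC)(CC)CC | intermediate
8 | bromomagnesium enolate of the 3-vinyl ketone (vinyl trans to OSiEt3) | C=C[C@@H]1C(C)=C(O[Mg]Br)CC[C@@]1(C)O[Si](CC)(CC)CC | intermediate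
9 | (3R,4R)-2,4-dimethyl-4-(triethylsilyloxy)-1-(trimethylsilyloxy)-3-vinylcyclohex-1-ene (vinyl trans to OSiEt3) | C=C[C@@H]1C(C)=C(O[Si](C)(C)C)CC[C@@]1(C)O[Si](CC)(CC)CC | intermediate
10 | 4,6-dimethyl-4-(triethylsilyloxy)-1-(trimethylsilyloxy)-5-vinylbicyclo[4.1.0]heptane; cyclopropane CH2 (C9) trans to vinyl and cis to OSiEt3; vinyl trans to OSiEt3 | C=C[C@@H]1[C@@]2(C)C[C@@]2(O[Si](C)(C)C)CC[C@@]1(C)O[Si](CC)(CC)CC | intermediate
11 | ozonide (1,2,4-trioxolane) of the vinyl group of 10 | C1(OOCO1)[C@@H]2[C@@]3(C)C[C@@]3(O[Si](C)(C)C)CC[C@@]2(C)O[Si](CC)(CC)CC | intermediate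
12 | 1,3-dimethyl-3-(triethylsilyloxy)-6-(trimethylsilyloxy)bicyclo[4.1.0]heptane-2-carbaldehyde; CHO (C6) trans to OSiEt3 and trans to the cyclopropane CH2 | O=C[C@@H]1[C@@]2(C)C[C@@]2(O[Si](C)(C)C)CC[C@@]1(C)O[Si](CC)(CC)CC | intermediate
13 | dimethyl itaconate | C=C(C(=O)OC)CC(=O)OC | starting material
14 | 3-(methoxycarbonyl)but-3-enoic acid | C=C(C(=O)OC)CC(=O)O | intermediate
15 | (S)-4-benzyl-1,3-oxazolidin-2-one | O=C1N[C@@H](Cc2ccccc2)CO1 | starting material
16 | mixed anhydride of 14 with pivalic acid | C=C(C(=O)OC)CC(=O)OC(=O)C(C)(C)C | intermediate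
17 | N-lithio-(S)-4-benzyl-1,3-oxazolidin-2-one | O=C1N([Li])[C@@H](Cc2ccccc2)CO1 | intermediate
18 | (4S)-4-benzyl-3-[3-(methoxycarbonyl)but-3-enoyl]-1,3-oxazolidin-2-one | C=C(C(=O)OC)CC(=O)N1[C@@H](Cc2ccccc2)COC1=O | intermediate
19 | dibutylboron Z-enolate of 18 | C=C(C(=O)OC)/C=C(\OB(CCCC)CCCC)N1[C@@H](Cc2ccccc2)COC1=O | intermediate
20 | dibutylboron aldolate (O6–B) of the syn adduct | C=C(C(=O)OC)[C@H](C(=O)N1[C@@H](Cc2ccccc2)COC1=O)[C@H](OB(CCCC)CCCC)[C@@H]3[C@@]4(C)C[C@@]4(O[Si](C)(C)C)CC[C@@]3(C)O[Si](CC)(CC)CC | intermediate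
21 | (4S)-4-benzyl-3-{(2S,3R)-3-hydroxy-2-[1-(methoxycarbonyl)ethenyl]-3-[the bicycloheptyl unit of 12]propanoyl}-1,3-oxazolidin-2-one; C6 and C7 as in the target | C=C(C(=O)OC)[C@H](C(=O)N1[C@@H](Cc2ccccc2)COC1=O)[C@H](O)[C@@H]3[C@@]4(C)C[C@@]4(O[Si](C)(C)C)CC[C@@]3(C)O[Si](CC)(CC)CC | intermediate
22 | 6-O-triethylsilyl ether of 21 | C=C(C(=O)OC)[C@H](C(=O)N1[C@@H](Cc2ccccc2)COC1=O)[C@H](O[Si](CC)(CC)CC)[C@@H]3[C@@]4(C)C[C@@]4(O[Si](C)(C)C)CC[C@@]3(C)O[Si](CC)(CC)CC | intermediate
23 | cyclopropanol from 22 (free OH on C1; imide at C8) | C=C(C(=O)OC)[C@H](C(=O)N1[C@@H](Cc2ccccc2)COC1=O)[C@H](O[Si](CC)(CC)CC)[C@@H]3[C@@]4(C)C[C@@]4(O)CC[C@@]3(C)O[Si](CC)(CC)CC | intermediate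
24 | C8 primary alcohol: methyl 3-(hydroxymethyl)-2-methylidene-4-(triethylsilyloxy)-4-[ring A cyclopropanol unit]butanoate; C6 and C7 as in the target | C=C(C(=O)OC)[C@H](CO)[C@H](O[Si](CC)(CC)CC)[C@@H]1[C@@]2(C)C[C@@]2(O)CC[C@@]1(C)O[Si](CC)(CC)CC | intermediate
25 | C8 aldehyde: methyl 3-formyl-2-methylidene-4-(triethylsilyloxy)-4-[ring A cyclopropanol unit]butanoate | C=C(C(=O)OC)[C@H](C=O)[C@H](O[Si](CC)(CC)CC)[C@@H]1[C@@]2(C)C[C@@]2(O)CC[C@@]1(C)O[Si](CC)(CC)CC | intermediate
26 | ethylzinc cyclopropoxide of 25 | C=C(C(=O)OC)[C@H](C=O)[C@H](O[Si](CC)(CC)CC)[C@@H]1[C@@]2(C)C[C@@]2(O[Zn]CC)CC[C@@]1(C)O[Si](CC)(CC)CC | intermediate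
27 | zinc homoenolate: C1 ketone with C9–Zn–Et on the quaternary C10 | C=C(C(=O)OC)[C@H](C=O)[C@H](O[Si](CC)(CC)CC)[C@@H]1[C@@](C)(C[Zn]CC)C(=O)CC[C@@]1(C)O[Si](CC)(CC)CC | intermediate
28 | ethylzinc 8α-alkoxide of 29 | C=C(C(=O)OC)[C@H]1[C@H](O[Si](CC)(CC)CC)[C@@H]2[C@@](C)(C[C@@H]1O[Zn]CC)C(=O)CC[C@@]2(C)O[Si](CC)(CC)CC | intermediate
29 | methyl 8α-hydroxy-1-oxo-4α,6α-bis(triethylsilyloxy)eudesm-11(13)-en-12-oate (5αH, 7αH, 10β-methyl) | C=C(C(=O)OC)[C@H]1[C@H](O[Si](CC)(CC)CC)[C@@H]2[C@@](C)(C[C@@H]1O)C(=O)CC[C@@]2(C)O[Si](CC)(CC)CC | intermediate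
30 | methyl 8α-acetoxy-1-oxo-4α,6α-bis(triethylsilyloxy)eudesm-11(13)-en-12-oate | C=C(C(=O)OC)[C@H]1[C@H](O[Si](CC)(CC)CC)[C@@H]2[C@@](C)(C[C@@H]1OC(C)=O)C(=O)CC[C@@]2(C)O[Si](CC)(CC)CC | intermediate
31 | methyl 8α-acetoxy-1β-hydroxy-4α,6α-bis(triethylsilyloxy)eudesm-11(13)-en-12-oate | C=C(C(=O)OC)[C@H]1[C@H](O[Si](CC)(CC)CC)[C@@H]2[C@@](C)(C[C@@H]1OC(C)=O)[C@H](O)CC[C@@]2(C)O[Si](CC)(CC)CC | intermediate
32 | methyl 8α-acetoxy-1β,4α,6α-trihydroxyeudesm-11(13)-en-12-oate (CNP0272656.1) | C=C(C(=O)OC)[C@H]1[C@H](O)[C@@H]2[C@@](C)(C[C@@H]1OC(C)=O)[C@H](O)CC[C@@]2(C)O | target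

**Step count and risks**

Total steps: 19. Longest linear sequence: 17 (steps 1–8 and 11–19); steps 9–10 make imide 18 in a branch.

Most likely to fail:

1. Step 16. The zinc cyclopropoxide may be slow to open, and the basic zinc species may instead enolise the C8 aldehyde (loss of C7 configuration, migration of the C11=C13 bond into conjugation, β-elimination of the C6 silyloxy group). The product alkoxide may also lactonise onto C12, and the reactive conformer has to carry the C14/C15 syn-diaxial interaction. Fallback with known chemistry, setting out from 25: electrophilic ring-opening iodination of the cyclopropanol with N-iodosuccinimide (CH2Cl2, 0 °C) should give the β-iodo ketone F1, which cannot eliminate because C10 is quaternary. Cobalt-catalysed alkylchromium addition (CrCl2 in excess, catalytic cobalt phthalocyanine Co(C32H16N8), DMF, rt), a Nozaki–Hiyama-type reaction in which alkylchromium reagents add to aldehydes but not to ketones or esters, would then close ring B and return to the route at 29.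

2. Step 11. The aldehyde, flanked by two quaternary carbons, may add too slowly to the boron enolate, which can then isomerise into conjugation, and the substrate's own facial bias may erode the reagent control. Fallback setting out from 12: methyl 4-hydroxybut-2-ynoate is silylated (Et3SiCl, imidazole) to methyl 4-(triethylsilyloxy)but-2-ynoate F2. Syn-hydroalumination (i-Bu2AlH, HMPA, THF) and trapping with ICH2B(pin) gives the allylboronate methyl (2Z)-2-[(pinacolboryl)methyl]-4-(triethylsilyloxy)but-2-enoate F3. Thermal allylboration of 12 (toluene, 80 °C) through a closed chair would give the homoallylic alcohol F4 with the same O6/C8 relation as the aldol, its facial selectivity resting on the substrate alone. Silylation (Et3SiOTf, 2,6-lutidine) gives the tris-silyl ether F5, and PPTS in MeOH removes the primary triethylsilyl and the trimethylsilyl groups, coming back to the route at 24. This path also bypasses steps 12–14.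

3. Step 14. The C8 alkoxide formed on reduction may lactonise onto the C12 ester, and hydride may open the oxazolidinone ring of the hindered imide or add to the acrylate. Fallback setting out from 21: transamination directed by the free 6-hydroxyl (Me3Al, MeONHMe·HCl, CH2Cl2, −20 → 0 °C) gives the Weinreb amide F6. Silylation (Et3SiOTf, 2,6-lutidine) gives its 6-O-triethylsilyl ether F7, and PPTS in MeOH frees the cyclopropanol F8. Reduction with i-Bu2AlH (THF, −78 °C, one extra equivalent for the cyclopropanol) then stops at the chelated tetrahedral intermediate and releases aldehyde 25 on work-up, so no C8 alkoxide is formed; the route is rejoined at 25.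

**Further compounds**

F1 | step 16 | β-iodo ketone: C1 ketone with CH2I (C9) on C10, C8 aldehyde kept | C=C(C(=O)OC)[C@H](C=O)[C@H](O[Si](CC)(CC)CC)[C@@H]1[C@@](C)(CI)C(=O)CC[C@@]1(C)O[Si](CC)(CC)CC
F2 | step 11 | methyl 4-(triethylsilyloxy)but-2-ynoate | COC(=O)C#CCO[Si](CC)(CC)CC
F3 | step 11 | methyl (2Z)-2-[(4,4,5,5-tetramethyl-1,3,2-dioxaborolan-2-yl)methyl]-4-(triethylsilyloxy)but-2-enoate | COC(=O)/C(CB1OC(C)(C)C(C)(C)O1)=C\CO[Si](CC)(CC)CC
F4 | step 11 | allylboration adduct: free 6-hydroxyl, C8 as CH2OSiEt3, C6/C7 as in the target | C=C(C(=O)OC)[C@H](CO[Si](CC)(CC)CC)[C@H](O)[C@@H]1[C@@]2(C)C[C@@]2(O[Si](C)(C)C)CC[C@@]1(C)O[Si](CC)(CC)CC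
F5 | step 11 | 6-O-triethylsilyl ether of F4 | C=C(C(=O)OC)[C@H](CO[Si](CC)(CC)CC)[C@H](O[Si](CC)(CC)CC)[C@@H]1[C@@]2(C)C[C@@]2(O[Si](C)(C)C)CC[C@@]1(C)O[Si](CC)(CC)CC
F6 | step 14 | Weinreb amide (N-methoxy-N-methylamide at C8) with free 6-hydroxyl | C=C(C(=O)OC)[C@H](C(=O)N(C)OC)[C@H](O)[C@@H]1[C@@]2(C)C[C@@]2(O[Si](C)(C)C)CC[C@@]1(C)O[Si](CC)(CC)CC
F7 | step 14 | 6-O-triethylsilyl ether of F6 | C=C(C(=O)OC)[C@H](C(=O)N(C)OC)[C@H](O[Si](CC)(CC)CC)[C@@H]1[C@@]2(C)C[C@@]2(O[Si](C)(C)C)CC[C@@]1(C)O[Si](CC)(CC)CC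
F8 | step 14 | cyclopropanol from F7 (Me3Si removed) | C=C(C(=O)OC)[C@H](C(=O)N(C)OC)[C@H](O[Si](CC)(CC)CC)[C@@H]1[C@@]2(C)C[C@@]2(O)CC[C@@]1(C)O[Si](CC)(CC)CC
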